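I began with the amounts in birch, the flask asked about: against 0.51 M of substrate it held 0.561 M of partner, 0.459 M of third reagent and 0.255 M of second reagent, while maple, the earlier run, had 0.84 M of partner at −14 °C.

common to all: substrate 0.51 M; second reagent 0.255 M; third reagent 0.459 M

| charge | partner | temperature | remark | time |
|---|---|---|---|---|
| birch | 0.561 M | −20 °C | the very flask that is asked about, followed so far |  |
| maple | 0.84 M | −14 °C | run made earlier |  |
| flask | 0.561 M | −20 °C |  | 40 h |

| run | time / h | target / % | substrate / % |
|---|---|---|---|
| birch | 4.00 | 7.3 | 31.1 |
| birch | 10.0 | 22.1 | 12.1 |
| birch | 20.0 | 33.1 | 3.8 |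
| birch | 30.0 | 35.8 | 1.4 |
| birch | 40.0 | 38.4 | 0 |
| maple | 0.667 | 2.4 | 51.5 |
| maple | 2.00 | 9.7 | 18.9 |
| maple | 4.00 | 21.7 | 7.5 |
| maple | 6.00 | 29.4 | 1.1 |
| maple | 8.00 | 34.1 | 1.8 |

(scatter of a reading: 1 percentage point)

- blue: at 40 h add substrate, 50.0 % of the amount charged, then wait 40 h
- violet: change nothing and wait 40 h more
- green: at 40 h add second reagent, 100 % of the amount charged, then wait 40 h
- teal: at 40 h raise the temperature by 15 K, then wait 40 h

- the volume of additions can be left aside
- a reading or a percentage of target counts all its forms, free or not

* target, in percent of the substrate first charged, at 40 h
* what to do for the largest gain in target; "none" if nothing gains more than 2 percentage points (blue / violet / green / teal / none)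
* target present, in percent of the substrate first charged, after blue
* target present, in percent of the substrate first charged, after violet

In birch I first took the waiting pool, the part of the charged substrate that read as neither substrate nor target: it was 65.8 % at 10.0 h and 61.6 % at 40.0 h. If that pool had drained into target by a pseudo-first-order step, target's rate divided by the pool would have held still, but the readings gave 0.0375 /h early and 0.00422 /h late, so the early value was about ten times the late one, with the pool little changed. I read this as a pool waiting for a reagent that was being used up, and the smallest charge in birch was second reagent. The ratio 50.0 %, [second reagent] over [substrate] as charged, I called the reagent ceiling: assuming each target spent one second reagent, this made it the limiting reagent and capped target there. Measured on the first charge, blue left the ceiling at 50.0 %, whereas green raised it to 100 %, so I chose green and put now near 38.4 %. I did not count on the gap of 12 percentage points under the ceiling for violet.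

The forecast gave 37.8 % for now, 60 % after blue and 39.5 % after violet, and it chose blue, holding that “fresh substrate should make new target”; on that choice my reckoning parted from it.

The flask gave 37.4 % at 40 h, 38.1 % after blue and 38.3 % after violet, and green was best, gaining 39 points.

    substrate + partner → intermediate A (k = 0.0120 /M/min, Ea = 53.0 kJ/mol)
    second reagent + intermediate A → intermediate B (k = 0.00600 /M/min, Ea = 65.0 kJ/mol)
    third reagent + intermediate B → target (k = 0.0510 /M/min, Ea = 60.0 kJ/mol)
    substrate + second reagent → side product (k = 0.00300 /M/min, Ea = 54.0 kJ/mol)
    crystals ⇌ target, rate k5*(cs5 - [target]) while solid is left; crystals form when [target] > cs5 (solubility = 7.00 mM, k = 0.600 /min)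
    (constants at −20 °C)

In birch the half-life of substrate by its step with partner was 1.7 h as charged, whereas at 40.0 h the half-life of intermediate A by its step with second reagent was 19 d, with second reagent at 1.68 % of its charge, intermediate A at 50.2 %, and target, side product and intermediate B together at 49.2 % against the ceiling of 50.0 %. In the neighbouring flask, the same recipe with 0.31 M of substrate, the ceiling was 82.3 %, of which 71.1 % had been spent by 40.0 h, when side product stood at 11.1 % and target at 59.5 %.

The data were computed for substances that don't exist, and the scatter is random.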